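Numbering: ring A = 3,4,5-trimethoxyphenyl, C7 = ketone carbon, C8 = stereocentre, C9 = its methyl group, ring B = 4-allyl-2,6-dimethoxyphenyl, bound to C8 through oxygen.
Retrosynthesis cuts, in this order, the ring A–C7 bond (acyl cross-coupling of a thioester), the C8–C9 bond (enolate methylation) and the O–C8 ether bond (Williamson alkylation with a two-carbon acid).
Enabling feature: C8 sits between acyl carbon C7 and the ring B ether oxygen and carries only the small methyl C9, so an aryloxyacetyl (glycolate-type) enolate can accept C9 as an electrophile on one face.
Forward: both arene rings are bought and no ring is formed; the chain is joined as ring B–O–C8–C7 first, then C9, then ring A.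
Stereochemistry: the single centre C8 (R) comes from the benzyl group of an (S)-4-benzyloxazolidinone carried on C7, and every later step avoids strong base so that C8 is not epimerised.

Key step: step 3

Remark: the two C8-epimeric imides from the methylation are assumed to be separable on silica gel or by crystallisation, as is usual for N-acyloxazolidinone diastereomers.

Step 1
Reactants: 1 4-allyl-2,6-dimethoxyphenol; 2 bromoacetic acid
Product: 3 (4-allyl-2,6-dimethoxyphenoxy)acetic acid
Conditions: NaOH, H2O, 90 °C; acidic work-up (HCl)
Reagents that add atoms: none
Why: Williamson ether synthesis in which the phenoxide displaces bromide from bromoacetate by SN2, a routine way to aryloxyacetic acids from eugenol-type phenols, and the allyl group should not move into conjugation in aqueous NaOH at this temperature.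

Step 2
Reactants: 3 (4-allyl-2,6-dimethoxyphenoxy)acetic acid; 4 (S)-4-benzyloxazolidin-2-one
Product: 6 (S)-4-benzyl-3-[(4-allyl-2,6-dimethoxyphenoxy)acetyl]oxazolidin-2-one, via mixed pivalic anhydride 5 (not isolated)
Conditions: t-BuCOCl, Et3N, THF, −20 °C; then LiCl, 4, −20 °C → rt
Reagents that add atoms: pivaloyl chloride, CC(C)(C)C(=O)Cl (its atoms appear only in 5)
Why: Mixed-anhydride N-acylation of an oxazolidinone (LiCl/Et3N variant), in which the tert-butyl group of 5 steers the lithium-activated carbamate nitrogen of 4 to the unhindered aryloxyacetyl carbonyl, while the C4 stereocentre of the auxiliary takes no part.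

Step 3
Reactants: 6 (S)-4-benzyl-3-[(4-allyl-2,6-dimethoxyphenoxy)acetyl]oxazolidin-2-one; 7 iodomethane
Product: 9 (S)-4-benzyl-3-[(R)-2-(4-allyl-2,6-dimethoxyphenoxy)propanoyl]oxazolidin-2-one, via sodium Z enolate 8 (not isolated)
Conditions: NaN(SiMe3)2, THF, −78 °C; then MeI, −78 → −40 °C
Reagents that add atoms: iodomethane (compound 7), CI
Why: NaN(SiMe3)2 removes one C8 hydrogen, which is acidified by the imide carbonyl C7 and by the ring B ether oxygen, and gives the Z enolate 8, in which sodium bridges the enolate oxygen and the oxazolidinone carbonyl and thereby freezes rotation about the C7–N bond. Iodomethane is then attacked by C8 in an SN2 displacement of iodide that forms the C8–C9 bond, and no ring is closed in the step. The closest known reaction type is the Evans alkylation of sodium enolates of alkoxyacetyl (glycolate) imides with reactive halides, here carried over to an aryloxyacetyl imide. The one new stereocentre, C8, is controlled by the C4 benzyl group of the (S)-auxiliary, which covers one face of the planar chelate, so that the methyl group enters from the open face and C8 becomes (R). The step needs facial selectivity, C- rather than O-alkylation and deprotonation at C8 only; the rigid chelate, the soft iodide and the much lower acidity of the ring B ArCH2CH=CH2 group toward a silylamide base at −78 °C should secure these in turn. Since iodomethane is small, a minor share of the C8 epimer is to be expected and is removed as a diastereomer by chromatography or crystallisation of 9, which itself resists a second enolisation because of allylic strain.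

Step 4
Reactants: 9 (S)-4-benzyl-3-[(R)-2-(4-allyl-2,6-dimethoxyphenoxy)propanoyl]oxazolidin-2-one
Product: 10 S-ethyl (R)-2-(4-allyl-2,6-dimethoxyphenoxy)propanethioate
Conditions: EtSH, n-BuLi (gives LiSEt), THF, 0 °C, Ar; aqueous work-up
Reagents that add atoms: ethanethiol, CCS
Why: Thiolysis of an N-acyloxazolidinone with LiSEt, in which the soft, strongly nucleophilic but weakly basic thiolate adds to the exocyclic carbonyl C7 and expels the oxazolidinone anion, so that C8 should keep its (R) configuration, the aryl methyl ethers and the allyl group stay untouched at 0 °C, and auxiliary 4 is recovered.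

Step 5
Reactants: 10 S-ethyl (R)-2-(4-allyl-2,6-dimethoxyphenoxy)propanethioate; 11 3,4,5-trimethoxyphenylboronic acid
Product: 12 (R)-2-(4-allyl-2,6-dimethoxyphenoxy)-1-(3,4,5-trimethoxyphenyl)propan-1-one (target)
Conditions: Pd2(dba)3 (cat.), P(2-furyl)3, Cu(O2CC4H3S), THF, 50 °C, Ar; neutral work-up
Reagents that add atoms: none
Why: Liebeskind–Srogl thioester–boronic acid coupling, in which zerovalent palladium inserts into the C7–S bond, the monovalent copper carboxylate binds the thiolate while activating boron for transfer of ring A, and reductive elimination forms the ring A–C7 bond without added base, which the readily enolised alpha-aryloxy aryl ketone needs in order to keep C8 (R), as is known for alpha-amino thioesters.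

Compound list
1 | 4-allyl-2,6-dimethoxyphenol | C=CCc1cc(OC)c(O)c(OC)c1 | starting material
2 | bromoacetic acid | OC(=O)CBr | starting material
3 | (4-allyl-2,6-dimethoxyphenoxy)acetic acid | OC(=O)COc1c(OC)cc(CC=C)cc1OC | intermediate
4 | (S)-4-benzyloxazolidin-2-one | O=C1N[C@@H](Cc2ccccc2)CO1 | starting material
5 | (4-allyl-2,6-dimethoxyphenoxy)acetic pivalic anhydride, not isolated | CC(C)(C)C(=O)OC(=O)COc1c(OC)cc(CC=C)cc1OC | intermediate
6 | (S)-4-benzyl-3-[(4-allyl-2,6-dimethoxyphenoxy)acetyl]oxazolidin-2-one | O=C1OC[C@H](Cc2ccccc2)N1C(=O)COc1c(OC)cc(CC=C)cc1OC | intermediate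
7 | iodomethane | CI | starting material
8 | sodium Z enolate of 6 (enolate oxygen and aryloxy group cis), not isolated | [Na+].O=C1OC[C@H](Cc2ccccc2)N1/C([O-])=C/Oc1c(OC)cc(CC=C)cc1OC | intermediate
9 | (S)-4-benzyl-3-[(R)-2-(4-allyl-2,6-dimethoxyphenoxy)propanoyl]oxazolidin-2-one | O=C1OC[C@H](Cc2ccccc2)N1C(=O)[C@@H](C)Oc1c(OC)cc(CC=C)cc1OC | intermediate
10 | S-ethyl (R)-2-(4-allyl-2,6-dimethoxyphenoxy)propanethioate | CCSC(=O)[C@@H](C)Oc1c(OC)cc(CC=C)cc1OC | intermediate
11 | 3,4,5-trimethoxyphenylboronic acid | COc1cc(B(O)O)cc(OC)c1OC | starting material
12 | (R)-2-(4-allyl-2,6-dimethoxyphenoxy)-1-(3,4,5-trimethoxyphenyl)propan-1-one | C=CCc1cc(OC)c(O[C@H](C)C(=O)c2cc(OC)c(OC)c(OC)c2)c(OC)c1 | target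

Total step count: 5. Longest linear sequence: 5 steps (1 → 3 → 6 → 9 → 10 → 12).

Steps most likely to fail

1. Step 3. The small electrophile may be discriminated poorly between the two enolate faces. Enolate 8 may also break down by loss of the auxiliary anion (ketene pathway) before the rather slow methylation is complete. The fallback replaces auxiliary control with chiral-pool material and inversion. It sets out from phenol 1, which is joined under Mitsunobu conditions (PPh3, DIAD, THF, 0 °C → rt) to commercial ethyl (S)-lactate, CCOC(=O)[C@H](C)O. SN2 inversion at the carbinol carbon should give ethyl (R)-2-(4-allyl-2,6-dimethoxyphenoxy)propanoate F1. Treating this ester with AlMe3/EtSH in CH2Cl2 (aluminium thiolate exchange of OEt for SEt) brings the material back to the route at thioester 10.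

2. Step 5. Transfer of ring A from boron may be slow, with protodeboronation competing. The acylpalladium species may lose CO, or the configuration at C8 may erode in the enolisable product on prolonged heating. The fallback uses acyl substitution through a chelated tetrahedral intermediate instead of catalysis. It sets out from imide 9, which is transamidated with MeONHMe·HCl/AlMe3 in CH2Cl2 to (R)-2-(4-allyl-2,6-dimethoxyphenoxy)-N-methoxy-N-methylpropanamide F2. Addition of 3,4,5-trimethoxyphenylmagnesium bromide F3, made from commercial 5-bromo-1,2,3-trimethoxybenzene and Mg in THF, at −20 to 0 °C should give a magnesium chelate. This chelate holds until a cold dilute HCl quench and then releases the ketone, so the route is rejoined at target 12.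

3. Step 4. The thiolate may attack the ring carbonyl and open the oxazolidinone, the hindered C7 carbonyl may react slowly, or excess thiolate may epimerise C8 in the thioester. The fallback uses hydrolysis followed by separate activation. It sets out from imide 9, which is cleaved with LiOH/H2O2 in THF–H2O at 0 °C (Na2SO3 work-up) to (R)-2-(4-allyl-2,6-dimethoxyphenoxy)propanoic acid F4. Carbodiimide coupling of this acid with EtSH (EDC, HOBt, CH2Cl2, 0 °C) returns to the route at thioester 10.

Further compounds
F1 | step 3 | ethyl (R)-2-(4-allyl-2,6-dimethoxyphenoxy)propanoate | CCOC(=O)[C@@H](C)Oc1c(OC)cc(CC=C)cc1OC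
F2 | step 5 | (R)-2-(4-allyl-2,6-dimethoxyphenoxy)-N-methoxy-N-methylpropanamide | CON(C)C(=O)[C@@H](C)Oc1c(OC)cc(CC=C)cc1OC
F3 | step 5 | 3,4,5-trimethoxyphenylmagnesium bromide | COc1cc([Mg]Br)cc(OC)c1OC
F4 | step 4 | (R)-2-(4-allyl-2,6-dimethoxyphenoxy)propanoic acid | OC(=O)[C@@H](C)Oc1c(OC)cc(CC=C)cc1OC
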